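**Assumption:** the target has no stereocentre and is achiral. "Single enantiomer" is read as the single (2E,6E) isomer drawn, so the two trisubstituted alkenes are the only stereo-elements to control.

## Retrosynthetic overview
1. Cacospongin D comes from its methyl ester by saponification.
2. The ArCH2–CH= bond is cut. An (E)-alkenylalane adds 1,4 to an o-quinone methide, which is made by dearomatising methyl 3-(chloromethyl)-4-hydroxybenzoate (from methylparaben, CH2O and HCl).
3. The alkenylalane comes from syn Zr-catalysed methylalumination of a C18 enyne. This sets the 2E alkene in the same flask as the coupling.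
4. The enyne comes from Negishi sp2–sp3 coupling of an (E)-alkenyl iodide with a homopropargylzinc. The iodide comes from methylalumination/iodination of a C13 alkyne (sets 6E), which is made from dihydro-β-ionone.
5. No ring is built. The cyclohexene and the arene are both bought, and the arene is only opened to the dienone and re-formed in the key step.

## Route

**Step 1**
Reactants: 1 dihydro-β-ionone, 4-(2,6,6-trimethylcyclohex-1-en-1-yl)butan-2-one
Product: 3 2-(but-3-yn-1-yl)-1,3,3-trimethylcyclohex-1-ene, via diethyl 4-(2,6,6-trimethylcyclohex-1-en-1-yl)but-1-en-2-yl phosphate 2 (not isolated)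
Conditions: LDA (1.05 equiv), THF, −78 °C; ClP(O)(OEt)2, −78 °C → rt; then LDA (2.3 equiv), THF, −78 °C → rt; H2O
Reagents that add atoms: diethyl chlorophosphate, CCOP(=O)(Cl)OCC (its atoms are carried in 2 only and leave again before 3)
Why: Kinetic LDA deprotonation takes the CH3 side, O-phosphorylation gives the terminal enol phosphate, and LDA-induced E2 loss of diethyl phosphate gives the terminal alkyne (Negishi methyl ketone → alkyne sequence), with no stereo-element made and the ring alkene inert to base.

**Step 2**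
Reactants: 3 2-(but-3-yn-1-yl)-1,3,3-trimethylcyclohex-1-ene
Product: 5 2-[(3E)-4-iodo-3-methylbut-3-en-1-yl]-1,3,3-trimethylcyclohex-1-ene, via dimethyl[(1E)-2-methyl-4-(2,6,6-trimethylcyclohex-1-en-1-yl)but-1-en-1-yl]alane 4 (not isolated)
Conditions: Me3Al (2 equiv), Cp2ZrCl2 (25 mol %), CH2Cl2, 0 °C → rt; then I2, THF, −30 → 0 °C; cold 1 M HCl, aq Na2S2O3 wash
Reagents that add atoms: trimethylaluminium, C[Al](C)C; iodine, II
Why: Negishi Zr-catalysed methylalumination adds CH3 and Al syn with Al on the terminal carbon, and iodinolysis of the C–Al bond goes with retention, so the later 6E alkene is fixed here while the tetrasubstituted alkene does not react.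

**Step 3**
Reactants: 5 2-[(3E)-4-iodo-3-methylbut-3-en-1-yl]-1,3,3-trimethylcyclohex-1-ene; 6 (4-bromobut-1-yn-1-yl)trimethylsilane
Product: 9 1,3,3-trimethyl-2-[(3E)-3-methyloct-3-en-7-yn-1-yl]cyclohex-1-ene, via [4-(trimethylsilyl)but-3-yn-1-yl]zinc bromide 7 (not isolated), via trimethyl[(5E)-6-methyl-8-(2,6,6-trimethylcyclohex-1-en-1-yl)oct-5-en-1-yn-1-yl]silane 8 (not isolated)
Conditions: 6, Zn dust, LiCl, THF, 50 °C; then 5, PdCl2(dppf) (3 mol %), THF, rt; then MeOH, K2CO3, rt
Reagents that add atoms: zinc, [Zn] (carried in 7 only, lost again before 8)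
Why: In this Negishi sp3–sp2 cross-coupling, oxidative addition to the alkenyl iodide and reductive elimination both go with retention so E is kept, dppf suppresses β-hydride elimination, and base-catalysed methanolysis then removes the alkynyl silane.

**Step 4**
Reactants: 10 methyl 4-hydroxybenzoate (methylparaben)
Product: 11 methyl 3-(chloromethyl)-4-hydroxybenzoate
Conditions: 37 % aq CH2O (1.2 equiv), conc. HCl, HCl (g), 45 °C; product filtered off
Reagents that add atoms: formaldehyde, C=O; hydrogen chloride, Cl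
Why: In this Blanc chloromethylation the OH directs to one of the two equivalent ortho positions (para is blocked), and the ester deactivates the ring enough to stop at mono-substitution and keep the benzylic chloride isolable, as in the chloromethylation of 4-hydroxyacetophenone.

**Step 5 (key step)**
Reactants: 9 1,3,3-trimethyl-2-[(3E)-3-methyloct-3-en-7-yn-1-yl]cyclohex-1-ene; 11 methyl 3-(chloromethyl)-4-hydroxybenzoate
Product: 15 methyl 3-[(2E,6E)-3,7-dimethyl-9-(2,6,6-trimethylcyclohex-1-en-1-yl)nona-2,6-dien-1-yl]-4-hydroxybenzoate, via [(1E,5E)-2,6-dimethyl-8-(2,6,6-trimethylcyclohex-1-en-1-yl)octa-1,5-dien-1-yl]dimethylalane 12 (not isolated), via lithium 2-(chloromethyl)-4-(methoxycarbonyl)phenoxide 13 (not isolated), via o-quinone methide methyl 3-methylidene-4-oxocyclohexa-1,5-diene-1-carboxylate 14 (not isolated)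
Conditions: (a) 9, Me3Al (2 equiv), Cp2ZrCl2 (20 mol %), CH2Cl2, 0 °C → rt; excess Me3Al and solvent off in vacuo, residue in toluene; (b) 11 (1.3 equiv), LiHMDS (1.3 equiv), THF, −78 °C, cannulated into (a) at −78 °C, then → rt over 3 h; cold 1 M HCl
Reagents that add atoms: trimethylaluminium, C[Al](C)C (CH3 stays in 15, AlMe2 in 12 only); lithium hexamethyldisilazide, [Li+].C[Si](C)(C)[N-][Si](C)(C)C (Li in 13 only)
Why: Proposed new method: phenoxide 13 binds the Lewis-acidic aluminium of 12, loss of LiCl on warming breaks the aromaticity to give the Al-bound s-cis enone 14, and the alkenyl ligand (sp2 transfers before CH3) passes to the exocyclic CH2 through a six-membered transition state with retention of the E geometry set by the syn Negishi methylalumination, driven by rearomatisation; the closest known reaction types are the Hooz-type 1,4-addition of alkenylalanes to s-cis enones and the addition of vinyl Grignard reagents to anionically generated o-quinone methides.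

**Step 6**
Reactants: 15 methyl 3-[(2E,6E)-3,7-dimethyl-9-(2,6,6-trimethylcyclohex-1-en-1-yl)nona-2,6-dien-1-yl]-4-hydroxybenzoate
Product: 16 cacospongin D
Conditions: LiOH (5 equiv), THF/MeOH/H2O, 55 °C; cold 1 M HCl to pH 3
Reagents that add atoms: lithium hydroxide, [Li+].[OH-]
Why: This BAc2 saponification needs warming because the phenoxide deactivates the ester, base leaves the three alkenes untouched, and a brief cold acidification avoids acid-induced chroman formation.

## Compound list
1 | dihydro-β-ionone, 4-(2,6,6-trimethylcyclohex-1-en-1-yl)butan-2-one | CC(=O)CCC1=C(C)CCCC1(C)C | starting material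
2 | diethyl 4-(2,6,6-trimethylcyclohex-1-en-1-yl)but-1-en-2-yl phosphate | C=C(CCC1=C(C)CCCC1(C)C)OP(=O)(OCC)OCC | intermediate
3 | 2-(but-3-yn-1-yl)-1,3,3-trimethylcyclohex-1-ene | C#CCCC1=C(C)CCCC1(C)C | intermediate
4 | dimethyl[(1E)-2-methyl-4-(2,6,6-trimethylcyclohex-1-en-1-yl)but-1-en-1-yl]alane | C[Al](C)/C=C(\C)CCC1=C(C)CCCC1(C)C | intermediate
5 | 2-[(3E)-4-iodo-3-methylbut-3-en-1-yl]-1,3,3-trimethylcyclohex-1-ene | I/C=C(\C)CCC1=C(C)CCCC1(C)C | intermediate
6 | (4-bromobut-1-yn-1-yl)trimethylsilane | C[Si](C)(C)C#CCCBr | starting material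
7 | [4-(trimethylsilyl)but-3-yn-1-yl]zinc bromide | Br[Zn]CCC#C[Si](C)(C)C | intermediate
8 | trimethyl[(5E)-6-methyl-8-(2,6,6-trimethylcyclohex-1-en-1-yl)oct-5-en-1-yn-1-yl]silane | C[Si](C)(C)C#CCC/C=C(\C)CCC1=C(C)CCCC1(C)C | intermediate
9 | 1,3,3-trimethyl-2-[(3E)-3-methyloct-3-en-7-yn-1-yl]cyclohex-1-ene | C#CCC/C=C(\C)CCC1=C(C)CCCC1(C)C | intermediate
10 | methyl 4-hydroxybenzoate | COC(=O)c1ccc(O)cc1 | starting material
11 | methyl 3-(chloromethyl)-4-hydroxybenzoate | COC(=O)c1ccc(O)c(CCl)c1 | intermediate
12 | [(1E,5E)-2,6-dimethyl-8-(2,6,6-trimethylcyclohex-1-en-1-yl)octa-1,5-dien-1-yl]dimethylalane | C[Al](C)/C=C(\C)CC/C=C(\C)CCC1=C(C)CCCC1(C)C | intermediate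
13 | lithium 2-(chloromethyl)-4-(methoxycarbonyl)phenoxide | [Li+].[O-]c1ccc(C(=O)OC)cc1CCl | intermediate
14 | methyl 3-methylidene-4-oxocyclohexa-1,5-diene-1-carboxylate (o-quinone methide) | O=C1C=CC(C(=O)OC)=CC1=C | intermediate
15 | methyl 3-[(2E,6E)-3,7-dimethyl-9-(2,6,6-trimethylcyclohex-1-en-1-yl)nona-2,6-dien-1-yl]-4-hydroxybenzoate | COC(=O)c1ccc(O)c(C/C=C(\C)CC/C=C(\C)CCC2=C(C)CCCC2(C)C)c1 | intermediate
16 | cacospongin D | CC1=C(CC/C(C)=C/CC/C(C)=C/Cc2cc(C(=O)O)ccc2O)C(C)(C)CCC1 | target

## Count and risks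
Total steps: 6. Longest linear sequence: 5 (1 → 3 → 5 → 9 → 15 → 16).

**Step 5 (most likely to fail).** The o-quinone methide may oligomerise, take up CH3 instead of the alkenyl group, or add to a chain alkene before the alkenyl transfer. The fallback gives up the quinone methide for a metal-catalysed sp2–sp3 cross-coupling. It sets out from 11, with 12 made from 9 as before, and comes back at 16.
- Compound 11 is acetylated without base (Ac2O, cat. H2SO4, 0 °C → rt) to methyl 4-acetoxy-3-(chloromethyl)benzoate F1, which can no longer expel chloride.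
- Alane 12 is coupled with F1 under Ni(0) catalysis (NiCl2(PPh3)2/n-BuLi, 5 mol %, THF, rt), with retention of alkene geometry. This gives methyl 4-acetoxy-3-[(2E,6E)-3,7-dimethyl-9-(2,6,6-trimethylcyclohex-1-en-1-yl)nona-2,6-dien-1-yl]benzoate F2.
- Excess LiOH in THF/MeOH/H2O then cleaves both esters and gives 16 directly.

**Step 4.** The risks are double chloromethylation, diarylmethane formation and self-condensation of 11. The fallback replaces electrophilic chloromethylation by a chelation-controlled formylation followed by redox adjustment. It sets out from 10 and comes back at 11.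
- Mg-mediated ortho-formylation (MgCl2, Et3N, (CH2O)n, MeCN, reflux) is strictly mono and ortho. It gives methyl 3-formyl-4-hydroxybenzoate F3.
- NaBH4 in MeOH at 0 °C gives methyl 4-hydroxy-3-(hydroxymethyl)benzoate F4.
- Stirring F4 with conc. HCl/CH2Cl2 at rt exchanges only the benzylic OH and gives 11.

**Step 1.** The risks are enolate regiochemistry and allene or internal alkyne by-products. The fallback drops the alkyne/carbometalation logic for this half of the chain in favour of olefination and allylic alkylation. It sets out from 1 and comes back at 8, so it also bypasses step 2 and the coupling of step 3.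
- Horner–Wadsworth–Emmons reaction of 1 (triethyl phosphonoacetate, NaH, THF) gives ethyl (2E)-3-methyl-5-(2,6,6-trimethylcyclohex-1-en-1-yl)pent-2-enoate F5. The minor Z isomer is removed by chromatography.
- DIBAL-H (CH2Cl2, −78 °C) gives (2E)-3-methyl-5-(2,6,6-trimethylcyclohex-1-en-1-yl)pent-2-en-1-ol F6.
- PBr3 (Et2O, 0 °C) gives 2-[(3E)-5-bromo-3-methylpent-3-en-1-yl]-1,3,3-trimethylcyclohex-1-ene F7.
- SN2 alkylation of lithiated 1-(trimethylsilyl)propyne (n-BuLi, THF, −78 °C) with F7 gives 8.

## Further compounds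
F1 | step 5 | methyl 4-acetoxy-3-(chloromethyl)benzoate | COC(=O)c1ccc(OC(C)=O)c(CCl)c1
F2 | step 5 | methyl 4-acetoxy-3-[(2E,6E)-3,7-dimethyl-9-(2,6,6-trimethylcyclohex-1-en-1-yl)nona-2,6-dien-1-yl]benzoate | COC(=O)c1ccc(OC(C)=O)c(C/C=C(\C)CC/C=C(\C)CCC2=C(C)CCCC2(C)C)c1
F3 | step 4 | methyl 3-formyl-4-hydroxybenzoate | COC(=O)c1ccc(O)c(C=O)c1
F4 | step 4 | methyl 4-hydroxy-3-(hydroxymethyl)benzoate | COC(=O)c1ccc(O)c(CO)c1
F5 | step 1 | ethyl (2E)-3-methyl-5-(2,6,6-trimethylcyclohex-1-en-1-yl)pent-2-enoate | CCOC(=O)/C=C(\C)CCC1=C(C)CCCC1(C)C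
F6 | step 1 | (2E)-3-methyl-5-(2,6,6-trimethylcyclohex-1-en-1-yl)pent-2-en-1-ol | OC/C=C(\C)CCC1=C(C)CCCC1(C)C
F7 | step 1 | 2-[(3E)-5-bromo-3-methylpent-3-en-1-yl]-1,3,3-trimethylcyclohex-1-ene | BrC/C=C(\C)CCC1=C(C)CCCC1(C)C
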